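Read each flask below as a titration of the base, followed by a race for whatever starting material survives it.

| setting | red | violet |
|---|---|---|
| starting material | 0.28 M | 0.28 M |
| reagent | 0.364 M | 0.364 M |
| base | 0.0140 M | 0.0140 M |
| temperature | 110 °C | 140 °C |
| time | 20 min | 20 min |

    starting material + reagent + by-product → target + 2 by-product (k1 = 0.089 L² mol⁻² s⁻¹, Ea1 = 65.0 kJ mol⁻¹)
    starting material + reagent → target + by-product (k2 = 5.9 × 10⁻⁴ L mol⁻¹ s⁻¹, Ea2 = 88.0 kJ mol⁻¹)
    base + by-product ⇌ salt, settled at all times (K3 = 11000 L mol⁻¹, ΔH3 = −5.00 kJ mol⁻¹)
    2 starting material → self-condensation product (k4 = 0.0089 L mol⁻¹ s⁻¹, Ea4 = 68.0 kJ mol⁻¹)
    target → over-reaction product (k5 = 2.2 × 10⁻⁶ s⁻¹, Ea5 = 121 kJ mol⁻¹)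
    (constants at 110 °C)

* the best flask by amount of target, in percent of the starting material charged; "all alike" if 1.5 percentage points covers them all (red / violet / all alike)
* amount of target at the end, in percent of the starting material charged, red
* amount of target at the end, in percent of the starting material charged, violet

- a species is counted by the starting material in it: one self-condensation product counts as two
- two of one species on the left: rate k times its square, two consumed each time
- at 110 °C the constants are as listed, elsewhere as the activation energies and enthalpies make them

Draw the target curve for red by hand. The catalysed route equals the uncatalysed route at a free by-product level of 0.00663 M. Where free and bound base stand equal, the balance allows far less than that, 9.09 × 10⁻⁵ M, so the curve starts on the uncatalysed route, at a slope of 0.0129 min⁻¹ as a fraction of the charge. Self-condensation bends it over, with a first half-life of 3.34 min.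

Divide the uncatalysed rate by the self-condensation rate, hold the reagent near its charge, and integrate. This gives the base toll N: twice the self-condensation constant times the base charge, over the uncatalysed constant times the reagent charge, 1.16. The starting-material charge cancels from N, and e^−N estimates the share of starting material alive when the target made equals the base charge, in red 31.3%, with the starting material spent on target itself not counted.

By this reckoning red's induction period ends in a knee at 7.33 min, with target at 5.00%. Autocatalysis follows: the catalysed route overtakes near 7.37% target. The estimated ceiling on the level is toll target plus survivors, 36.3%. My reckoning stops at that ceiling.

In violet, self-condensation speeds up by a factor of 4.7 and the uncatalysed route by a factor of 7.4, so N falls to 0.736. Estimated survivors rise to 47.9%, the knee is reckoned at 0.773 min, and the estimated ceiling is 52.9%. I commit to violet, without a yield.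

The forecast also says violet, and it does name yields: 14% for red and 26.5% for violet. Its ground is that when hot “the base is used up earlier with more starting material left”.

The simulation gives violet as best, with 24.5% against 10.3% in red. Red still held 10.7% of its starting material at 20.0 min, and its target stood at 18.1% by 200 min. Take the toll's target from each yield and divide by the estimated survivors: red's figure at 200 min gives a share of 0.419, and violet's at 20.0 min gives 0.407.

Now take a flask like red with 0.091 M of reagent. Its toll is 4.64, but the logarithm of the factor by which self-condensation lowers the starting material in 20 min is 1.94. So expect no knee, 2.09% target and 58.2% of the base left. The computed flask shows 2.00% target and 60% of its base still unbound.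

All constants were set for the occasion; the result is computed.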